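**Retrosynthetic overview**
1. Ring B (the pyran; target locants C1–C8a, side chain C1'–C7') is opened at O2–C3 and is formed last, by 6-endo-dig hydroalkoxylation of a C1-hydroxy ynenone.
2. The enyne is cut at C3–C1' (Sonogashira): fragment 1 is the ring-A ethynyl enone, fragment 2 is the (E)-vinyl iodide carrying C3', C4' and C5'.
3. Fragment 1: C5=C4a enone by Pd(OAc)2 dehydrosilylation, C7/C8 cis-diol by OsO4 anti to the C8a substituent, ring A and C8a by a new enantioselective Diels–Alder of a 2-silyloxy diene with a silyl enynoate.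
4. Fragment 2: C4'/C5' from D-isoleucine, C3' by chelation-controlled MeMgBr addition to an α-hydroxy β-stannyl enone, then iododestannylation.
5. Ring order: ring A first (Diels–Alder, step 3), ring B last (cycloisomerisation, step 18).

Assumption: the (S)-configured catalyst C24H24BNO·HN(SO2CF3)2 is taken to give (1S,6S)-6 in step 3 by analogy with its acrylate selectivity; if the sense is opposite, its (R)-enantiomer is used and nothing else changes.

**Route**

Step 1
Reactants: 1 3-methylbut-3-en-2-one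
Product: 2 2-methyl-3-[(triisopropylsilyl)oxy]buta-1,3-diene
Conditions: i-Pr3SiOTf, Et3N, CH2Cl2, 0 °C to rt
Reagents that add atoms: triisopropylsilyl trifluoromethanesulfonate, CC(C)[Si](C(C)C)(C(C)C)OS(=O)(=O)C(F)(F)F
Why: Soft enolisation and O-silylation (silyl enol ether formation) at the acetyl CH3, the only enolisable position, gives the 2-silyloxy diene.

Step 2
Reactants: 3 3-(trimethylsilyl)prop-2-ynal; 4 trimethyl phosphonoacetate
Product: 5 methyl (2E)-5-(trimethylsilyl)pent-2-en-4-ynoate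
Conditions: LiCl, i-Pr2NEt, MeCN, 0 °C to rt
Reagents that add atoms: none
Why: Horner–Wadsworth–Emmons olefination under Masamune–Roush conditions, in which the stabilised phosphonate gives the E-enoate.

Step 3
Reactants: 2 2-methyl-3-[(triisopropylsilyl)oxy]buta-1,3-diene; 5 methyl (2E)-5-(trimethylsilyl)pent-2-en-4-ynoate
Product: 6 methyl (1S,6S)-3-methyl-4-[(triisopropylsilyl)oxy]-6-[(trimethylsilyl)ethynyl]cyclohex-3-ene-1-carboxylate (ester and alkynyl trans)
Conditions: (S)-1-(2-methylphenyl)-3,3-diphenyltetrahydro-1H,3H-pyrrolo[1,2-c][1,3,2]oxazaborole (C24H24BNO, 20 mol%), HN(SO2CF3)2 (20 mol%), CH2Cl2, −78 to −20 °C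
Reagents that add atoms: none
Why: Proposed new method: an enantioselective Diels–Alder reaction catalysed by C24H24BNO·HN(SO2CF3)2 in which a β-alkynyl acrylate (2-en-4-ynoate) is the dienophile for a 3-methyl-2-silyloxy diene, a pairing not yet shown; the boron cation binds the ester carbonyl and holds the s-trans enoate against its aryl wall, the slim electron-withdrawing alkynyl group lowers the LUMO without steric cost, the diene terminus next to the OSi carbon (largest HOMO coefficient) bonds to the alkynyl-bearing β-carbon so the ester ends up para to OSi, the E geometry is carried suprafacially into the trans C8a/C4a pair, and the open enoate face fixes C8a; the closest known reaction is the same catalyst's Diels–Alder of 2-(triisopropylsilyloxy)buta-1,3-diene with 2,2,2-trifluoroethyl acrylate.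

Step 4
Reactants: 6 methyl (1S,6S)-3-methyl-4-[(triisopropylsilyl)oxy]-6-[(trimethylsilyl)ethynyl]cyclohex-3-ene-1-carboxylate
Product: 7 {(1S,6S)-3-methyl-4-[(triisopropylsilyl)oxy]-6-[(trimethylsilyl)ethynyl]cyclohex-3-en-1-yl}methanol
Conditions: LiAlH4, Et2O, −20 to 0 °C
Reagents that add atoms: none
Why: LiAlH4 ester reduction gives the primary alcohol (C1) while the silyl enol ether and silylalkyne are inert and no stereocentre is touched.

Step 5
Reactants: 7 {(1S,6S)-3-methyl-4-[(triisopropylsilyl)oxy]-6-[(trimethylsilyl)ethynyl]cyclohex-3-en-1-yl}methanol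
Product: 8 tert-butyl({(1S,6S)-3-methyl-4-[(triisopropylsilyl)oxy]-6-[(trimethylsilyl)ethynyl]cyclohex-3-en-1-yl}methoxy)dimethylsilane
Conditions: t-BuMe2SiCl, imidazole, DMF, rt
Reagents that add atoms: tert-butyldimethylsilyl chloride, CC(C)(C)[Si](C)(C)Cl
Why: Silyl ether protection of the primary alcohol, which also puts a bulky group on C8a to shield one ring face in step 7.

Step 6
Reactants: 8 tert-butyl({(1S,6S)-3-methyl-4-[(triisopropylsilyl)oxy]-6-[(trimethylsilyl)ethynyl]cyclohex-3-en-1-yl}methoxy)dimethylsilane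
Product: 9 (4S,5S)-4-{[(tert-butyldimethylsilyl)oxy]methyl}-2-methyl-5-[(trimethylsilyl)ethynyl]cyclohex-2-en-1-one
Conditions: Pd(OAc)2 (1.1 equiv), DMSO/MeCN, 40 °C
Reagents that add atoms: none
Why: Ito–Saegusa oxidation, in which the silyl enol ether hands its enolate to Pd(OAc)2 at C7 and β-hydride elimination of the ring C8–H gives the 2-methyl enone without touching C8a.

Step 7
Reactants: 9 (4S,5S)-4-{[(tert-butyldimethylsilyl)oxy]methyl}-2-methyl-5-[(trimethylsilyl)ethynyl]cyclohex-2-en-1-one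
Product: 10 (2S,3S,4S,5S)-4-{[(tert-butyldimethylsilyl)oxy]methyl}-2,3-dihydroxy-2-methyl-5-[(trimethylsilyl)ethynyl]cyclohexan-1-one
Conditions: OsO4 (5 mol%), N-methylmorpholine N-oxide, acetone/H2O, rt
Reagents that add atoms: osmium tetroxide, O=[Os](=O)(=O)=O; N-methylmorpholine N-oxide, C[N+]1([O-])CCOCC1; water, O
Why: Upjohn syn-dihydroxylation, in which OsO4 adds to C7=C8 from the face opposite the allylic CH2OSi group on C8a (the other face also carries the axial C4a–H), setting C7 and C8 as the cis-diol trans to C1.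

Step 8
Reactants: 10 (2S,3S,4S,5S)-4-{[(tert-butyldimethylsilyl)oxy]methyl}-2,3-dihydroxy-2-methyl-5-[(trimethylsilyl)ethynyl]cyclohexan-1-one
Product: 11 (2S,3S,4S,5S)-4-{[(tert-butyldimethylsilyl)oxy]methyl}-2-methyl-2,3-bis[(triethylsilyl)oxy]-5-[(trimethylsilyl)ethynyl]cyclohexan-1-one
Conditions: Et3SiOTf, 2,6-lutidine, CH2Cl2, −78 to 0 °C
Reagents that add atoms: triethylsilyl trifluoromethanesulfonate, CC[Si](CC)(CC)OS(=O)(=O)C(F)(F)F
Why: Silyl triflate silylation (silyl ether protection) caps the secondary and tertiary hydroxyls, blocking retro-aldol and α-ketol chemistry in the base step that follows.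

Step 9
Reactants: 11 (2S,3S,4S,5S)-4-{[(tert-butyldimethylsilyl)oxy]methyl}-2-methyl-2,3-bis[(triethylsilyl)oxy]-5-[(trimethylsilyl)ethynyl]cyclohexan-1-one
Product: 13 (4S,5S,6S)-4-{[(tert-butyldimethylsilyl)oxy]methyl}-6-methyl-5,6-bis[(triethylsilyl)oxy]-3-[(trimethylsilyl)ethynyl]cyclohex-2-en-1-one, via trimethylsilyl enol ether 12 (not isolated)
Conditions: LiN(SiMe3)2, Me3SiCl, THF, −78 °C; then Pd(OAc)2 (1.1 equiv), MeCN, rt
Reagents that add atoms: none
Why: Kinetic enolisation can occur only at C5 because C7 is quaternary, and Ito–Saegusa oxidation of the silyl enol ether then gives the C5=C4a enone conjugated to the alkyne, which erases the C4a stereocentre.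

Step 10
Reactants: 13 (4S,5S,6S)-4-{[(tert-butyldimethylsilyl)oxy]methyl}-6-methyl-5,6-bis[(triethylsilyl)oxy]-3-[(trimethylsilyl)ethynyl]cyclohex-2-en-1-one
Product: 14 (4S,5S,6S)-4-{[(tert-butyldimethylsilyl)oxy]methyl}-3-ethynyl-6-methyl-5,6-bis[(triethylsilyl)oxy]cyclohex-2-en-1-one
Conditions: AgNO3 (10 mol%), acetone/H2O/CH2Cl2, rt
Reagents that add atoms: none
Why: AgNO3-catalysed protodesilylation of the C(sp)–SiMe3 bond is chemoselective over the three O-silyl ethers and avoids base at the γ-acidic C8a.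

Step 11
Reactants: 15 D-isoleucine
Product: 16 (2R,3R)-2-hydroxy-3-methylpentanoic acid
Conditions: NaNO2, 1 M H2SO4 (aq), 0 °C to rt
Reagents that add atoms: water, O
Why: Diazotisation of the α-amino acid, in which the carboxylate displaces N2 to an α-lactone that water reopens, so the hydroxyl arrives with net retention (double inversion) at the future C4'.

Step 12
Reactants: 16 (2R,3R)-2-hydroxy-3-methylpentanoic acid
Product: 17 (2R,3R)-2-hydroxy-N-methoxy-N,3-dimethylpentanamide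
Conditions: MeNH(OMe)·HCl, EDC·HCl, HOBt, N-methylmorpholine, CH2Cl2, 0 °C to rt
Reagents that add atoms: N,O-dimethylhydroxylamine hydrochloride, CNOC.Cl
Why: Carbodiimide amide coupling through the HOBt ester gives the Weinreb amide without epimerising the α-hydroxy centre.

Step 13
Reactants: 17 (2R,3R)-2-hydroxy-N-methoxy-N,3-dimethylpentanamide; 18 (E)-1,2-bis(tributylstannyl)ethene
Product: 20 (1E,4R,5R)-4-hydroxy-5-methyl-1-(tributylstannyl)hept-1-en-3-one, via (E)-2-(tributylstannyl)vinyllithium 19 (not isolated)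
Conditions: 18, n-BuLi, THF, −78 °C; then 17 pre-treated with LiN(SiMe3)2 (1.05 equiv), THF, −78 to −40 °C
Reagents that add atoms: none
Why: Tin–lithium exchange gives the E-vinyllithium with retention, and its addition to the Weinreb amide (Weinreb ketone synthesis) stops at the chelated tetrahedral intermediate, so the E-stannyl enone forms without over-addition.

Step 14
Reactants: 20 (1E,4R,5R)-4-hydroxy-5-methyl-1-(tributylstannyl)hept-1-en-3-one
Product: 21 (1E,3S,4R,5R)-3,5-dimethyl-1-(tributylstannyl)hept-1-ene-3,4-diol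
Conditions: MeMgBr (3 equiv), Et2O/CH2Cl2, −78 °C
Reagents that add atoms: methylmagnesium bromide, C[Mg]Br
Why: Chelation-controlled Grignard 1,2-addition (Cram cyclic model), in which the ROMgBr alkoxide of the α-hydroxyl chelates the ketone oxygen and methyl attacks the face opposite the sec-butyl group, setting C3' as S.

Step 15
Reactants: 21 (1E,3S,4R,5R)-3,5-dimethyl-1-(tributylstannyl)hept-1-ene-3,4-diol
Product: 22 (1E,3S,4R,5R)-1-iodo-3,5-dimethylhept-1-ene-3,4-diol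
Conditions: I2, CH2Cl2, 0 °C
Reagents that add atoms: iodine, [I][I]
Why: Iododestannylation (ipso electrophilic substitution of the vinylstannane) replaces tin by iodine with retention of the E geometry.

Step 16
Reactants: 14 (4S,5S,6S)-4-{[(tert-butyldimethylsilyl)oxy]methyl}-3-ethynyl-6-methyl-5,6-bis[(triethylsilyl)oxy]cyclohex-2-en-1-one; 22 (1E,3S,4R,5R)-1-iodo-3,5-dimethylhept-1-ene-3,4-diol
Product: 23 (4S,5S,6S)-4-{[(tert-butyldimethylsilyl)oxy]methyl}-3-[(3E,5S,6R,7R)-5,6-dihydroxy-5,7-dimethylnon-3-en-1-yn-1-yl]-6-methyl-5,6-bis[(triethylsilyl)oxy]cyclohex-2-en-1-one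
Conditions: Pd(PPh3)4 (5 mol%), CuI (10 mol%), Et3N, degassed THF, rt
Reagents that add atoms: none
Why: Sonogashira coupling joins the terminal alkyne to the E-vinyl iodide (C3–C1' bond) with retention of alkene geometry, tolerating the free diol, while the tertiary amine base cannot add to the ynenone.

Step 17
Reactants: 23 (4S,5S,6S)-4-{[(tert-butyldimethylsilyl)oxy]methyl}-3-[(3E,5S,6R,7R)-5,6-dihydroxy-5,7-dimethylnon-3-en-1-yn-1-yl]-6-methyl-5,6-bis[(triethylsilyl)oxy]cyclohex-2-en-1-one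
Product: 24 (4S,5S,6S)-3-[(3E,5S,6R,7R)-5,6-dihydroxy-5,7-dimethylnon-3-en-1-yn-1-yl]-5,6-dihydroxy-4-(hydroxymethyl)-6-methylcyclohex-2-en-1-one
Conditions: HF·pyridine, pyridine, THF, 0 °C to rt
Reagents that add atoms: none
Why: Buffered fluoride-mediated desilylation removes all three O-silyl groups in one operation under conditions that spare the tertiary allylic alcohol and the base-sensitive ynenone.

Step 18
Reactants: 24 (4S,5S,6S)-3-[(3E,5S,6R,7R)-5,6-dihydroxy-5,7-dimethylnon-3-en-1-yn-1-yl]-5,6-dihydroxy-4-(hydroxymethyl)-6-methylcyclohex-2-en-1-one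
Product: 25 (7S,8S,8aS)-3-[(1E,3S,4R,5R)-3,4-dihydroxy-3,5-dimethylhept-1-en-1-yl]-7,8-dihydroxy-7-methyl-8,8a-dihydro-1H-isochromen-6(7H)-one
Conditions: AuCl(PPh3) (5 mol%), AgOTf (5 mol%), THF, 0 °C to rt
Reagents that add atoms: none
Why: AuCl(PPh3)/AgOTf-catalysed 6-endo-dig hydroalkoxylation (alkynol cycloisomerisation), in which the C1 hydroxyl attacks C3, the δ-carbon of the activated ynenone, and protonation at C4 closes ring B as the dienol ether, while the C8 hydroxyl cannot compete because its cyclisation would need a bridgehead alkene.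

**Compound list**
1 | 3-methylbut-3-en-2-one | CC(=O)C(C)=C | starting material
2 | 2-methyl-3-[(triisopropylsilyl)oxy]buta-1,3-diene | C=C(C)C(=C)O[Si](C(C)C)(C(C)C)C(C)C | intermediate
3 | 3-(trimethylsilyl)prop-2-ynal | O=CC#C[Si](C)(C)C | starting material
4 | trimethyl phosphonoacetate | COC(=O)CP(=O)(OC)OC | starting material
5 | methyl (2E)-5-(trimethylsilyl)pent-2-en-4-ynoate | COC(=O)/C=C/C#C[Si](C)(C)C | intermediate
6 | methyl (1S,6S)-3-methyl-4-[(triisopropylsilyl)oxy]-6-[(trimethylsilyl)ethynyl]cyclohex-3-ene-1-carboxylate | COC(=O)[C@H]1CC(C)=C(O[Si](C(C)C)(C(C)C)C(C)C)C[C@@H]1C#C[Si](C)(C)C | intermediate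
7 | {(1S,6S)-3-methyl-4-[(triisopropylsilyl)oxy]-6-[(trimethylsilyl)ethynyl]cyclohex-3-en-1-yl}methanol | OC[C@H]1CC(C)=C(O[Si](C(C)C)(C(C)C)C(C)C)C[C@@H]1C#C[Si](C)(C)C | intermediate
8 | tert-butyl({(1S,6S)-3-methyl-4-[(triisopropylsilyl)oxy]-6-[(trimethylsilyl)ethynyl]cyclohex-3-en-1-yl}methoxy)dimethylsilane | CC(C)(C)[Si](C)(C)OC[C@H]1CC(C)=C(O[Si](C(C)C)(C(C)C)C(C)C)C[C@@H]1C#C[Si](C)(C)C | intermediate
9 | (4S,5S)-4-{[(tert-butyldimethylsilyl)oxy]methyl}-2-methyl-5-[(trimethylsilyl)ethynyl]cyclohex-2-en-1-one | CC1=C[C@H](CO[Si](C)(C)C(C)(C)C)[C@@H](C#C[Si](C)(C)C)CC1=O | intermediate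
10 | (2S,3S,4S,5S)-4-{[(tert-butyldimethylsilyl)oxy]methyl}-2,3-dihydroxy-2-methyl-5-[(trimethylsilyl)ethynyl]cyclohexan-1-one | C[Si](C)(C)C#C[C@H]1CC(=O)[C@@](C)(O)[C@@H](O)[C@@H]1CO[Si](C)(C)C(C)(C)C | intermediate
11 | (2S,3S,4S,5S)-4-{[(tert-butyldimethylsilyl)oxy]methyl}-2-methyl-2,3-bis[(triethylsilyl)oxy]-5-[(trimethylsilyl)ethynyl]cyclohexan-1-one | C[Si](C)(C)C#C[C@H]1CC(=O)[C@@](C)(O[Si](CC)(CC)CC)[C@@H](O[Si](CC)(CC)CC)[C@@H]1CO[Si](C)(C)C(C)(C)C | intermediate
12 | trimethylsilyl enol ether of 11: (3R,4S,5S,6S)-4-{[(tert-butyldimethylsilyl)oxy]methyl}-6-methyl-5,6-bis[(triethylsilyl)oxy]-1-[(trimethylsilyl)oxy]-3-[(trimethylsilyl)ethynyl]cyclohex-1-ene | C[Si](C)(C)C#C[C@H]1C=C(O[Si](C)(C)C)[C@@](C)(O[Si](CC)(CC)CC)[C@@H](O[Si](CC)(CC)CC)[C@@H]1CO[Si](C)(C)C(C)(C)C | intermediate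
13 | (4S,5S,6S)-4-{[(tert-butyldimethylsilyl)oxy]methyl}-6-methyl-5,6-bis[(triethylsilyl)oxy]-3-[(trimethylsilyl)ethynyl]cyclohex-2-en-1-one | C[Si](C)(C)C#CC1=CC(=O)[C@@](C)(O[Si](CC)(CC)CC)[C@@H](O[Si](CC)(CC)CC)[C@@H]1CO[Si](C)(C)C(C)(C)C | intermediate
14 | (4S,5S,6S)-4-{[(tert-butyldimethylsilyl)oxy]methyl}-3-ethynyl-6-methyl-5,6-bis[(triethylsilyl)oxy]cyclohex-2-en-1-one | C#CC1=CC(=O)[C@@](C)(O[Si](CC)(CC)CC)[C@@H](O[Si](CC)(CC)CC)[C@@H]1CO[Si](C)(C)C(C)(C)C | intermediate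
15 | D-isoleucine, (2R,3R)-2-amino-3-methylpentanoic acid | CC[C@@H](C)[C@@H](N)C(=O)O | starting material
16 | (2R,3R)-2-hydroxy-3-methylpentanoic acid | CC[C@@H](C)[C@@H](O)C(=O)O | intermediate
17 | (2R,3R)-2-hydroxy-N-methoxy-N,3-dimethylpentanamide | CC[C@@H](C)[C@@H](O)C(=O)N(C)OC | intermediate
18 | (E)-1,2-bis(tributylstannyl)ethene | CCCC[Sn](CCCC)(CCCC)/C=C/[Sn](CCCC)(CCCC)CCCC | starting material
19 | (E)-2-(tributylstannyl)vinyllithium | [Li]/C=C/[Sn](CCCC)(CCCC)CCCC | intermediate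
20 | (1E,4R,5R)-4-hydroxy-5-methyl-1-(tributylstannyl)hept-1-en-3-one | CC[C@@H](C)[C@@H](O)C(=O)/C=C/[Sn](CCCC)(CCCC)CCCC | intermediate
21 | (1E,3S,4R,5R)-3,5-dimethyl-1-(tributylstannyl)hept-1-ene-3,4-diol | CC[C@@H](C)[C@@H](O)[C@@](C)(O)/C=C/[Sn](CCCC)(CCCC)CCCC | intermediate
22 | (1E,3S,4R,5R)-1-iodo-3,5-dimethylhept-1-ene-3,4-diol | CC[C@@H](C)[C@@H](O)[C@@](C)(O)/C=C/I | intermediate
23 | (4S,5S,6S)-4-{[(tert-butyldimethylsilyl)oxy]methyl}-3-[(3E,5S,6R,7R)-5,6-dihydroxy-5,7-dimethylnon-3-en-1-yn-1-yl]-6-methyl-5,6-bis[(triethylsilyl)oxy]cyclohex-2-en-1-one | CC[C@@H](C)[C@@H](O)[C@@](C)(O)/C=C/C#CC1=CC(=O)[C@@](C)(O[Si](CC)(CC)CC)[C@@H](O[Si](CC)(CC)CC)[C@@H]1CO[Si](C)(C)C(C)(C)C | intermediate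
24 | (4S,5S,6S)-3-[(3E,5S,6R,7R)-5,6-dihydroxy-5,7-dimethylnon-3-en-1-yn-1-yl]-5,6-dihydroxy-4-(hydroxymethyl)-6-methylcyclohex-2-en-1-one | CC[C@@H](C)[C@@H](O)[C@@](C)(O)/C=C/C#CC1=CC(=O)[C@@](C)(O)[C@@H](O)[C@@H]1CO | intermediate
25 | (7S,8S,8aS)-3-[(1E,3S,4R,5R)-3,4-dihydroxy-3,5-dimethylhept-1-en-1-yl]-7,8-dihydroxy-7-methyl-8,8a-dihydro-1H-isochromen-6(7H)-one | CC[C@@H](C)[C@@H](O)[C@@](C)(O)/C=C/C1=CC2=CC(=O)[C@@](C)(O)[C@@H](O)[C@@H]2CO1 | target

**Totals**
Total step count: 18.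
Longest linear sequence: 12 steps (steps 1, 3 to 10, 16 to 18, from compound 1).

**The three steps most likely to fail**

Step 3 (the proposed new Diels–Alder). The enynoate may be too unreactive or give low enantioselectivity. The fallback uses known chemistry, sets out from 2 and comes back at 12.
- Diene 2 and commercial 2,2,2-trifluoroethyl acrylate, the dienophile class for which C24H24BNO·HN(SO2CF3)2 catalysis with 2-silyloxy dienes is documented, give 2,2,2-trifluoroethyl (1R)-3-methyl-4-[(triisopropylsilyl)oxy]cyclohex-3-ene-1-carboxylate F1. This has the same spatial arrangement at C8a as 6; the descriptor changes only because the ring branches rank differently.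
- LiAlH4 reduces it to {(1R)-3-methyl-4-[(triisopropylsilyl)oxy]cyclohex-3-en-1-yl}methanol F2.
- t-BuMe2SiCl/imidazole gives tert-butyl({(1R)-3-methyl-4-[(triisopropylsilyl)oxy]cyclohex-3-en-1-yl}methoxy)dimethylsilane F3.
- Pd(OAc)2 (Ito–Saegusa) gives (4R)-4-{[(tert-butyldimethylsilyl)oxy]methyl}-2-methylcyclohex-2-en-1-one F4.
- OsO4/N-methylmorpholine N-oxide, anti to the CH2OSi group, gives (2S,3S,4S)-4-{[(tert-butyldimethylsilyl)oxy]methyl}-2,3-dihydroxy-2-methylcyclohexan-1-one F5.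
- Et3SiOTf/2,6-lutidine gives (2S,3S,4S)-4-{[(tert-butyldimethylsilyl)oxy]methyl}-2-methyl-2,3-bis[(triethylsilyl)oxy]cyclohexan-1-one F6.
- 2-Iodoxybenzoic acid in DMSO at 70 °C dehydrogenates it to (4S,5S,6S)-4-{[(tert-butyldimethylsilyl)oxy]methyl}-6-methyl-5,6-bis[(triethylsilyl)oxy]cyclohex-2-en-1-one F7.
- Silyl-triflate-promoted conjugate addition of Me3SiC≡CZnBr (Me3SiOTf, THF, −40 °C) to F7, anti to the CH2OSi group, gives the trimethylsilyl enol ether 12. The Pd(OAc)2 stage of step 9 then converts it into 13.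

Step 6 (Pd(OAc)2 oxidation of a hindered, tetrasubstituted triisopropylsilyl enol ether). Silicon-to-palladium transfer may be too slow. The fallback sets out from 8 and comes back at 9. N-Bromosuccinimide (THF, −78 °C) brominates the silyl enol ether at C7 to (2S,4S,5S)-2-bromo-4-{[(tert-butyldimethylsilyl)oxy]methyl}-2-methyl-5-[(trimethylsilyl)ethynyl]cyclohexan-1-one F8. Li2CO3/LiBr in DMF at 100 °C then dehydrobrominates into the ring (classical bromination–dehydrobromination) to give 9.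

Step 18 (ring-B closure on an unprotected pentaol). A 5-exo mode or acid-type side reactions of the tertiary allylic alcohol could compete. The fallback sets out from 24 and comes back at 25. Pyrrolidine (1.1 equiv, MeOH, 0 °C) adds in 1,6-fashion to the ynenone at C3 to give the dienaminone (4S,5S,6S)-3-[(1E,3E,5S,6R,7R)-5,6-dihydroxy-5,7-dimethyl-2-(pyrrolidin-1-yl)nona-1,3-dien-1-yl]-5,6-dihydroxy-4-(hydroxymethyl)-6-methylcyclohex-2-en-1-one F9. Pyridinium p-toluenesulfonate in wet THF then lets the C1 hydroxyl displace the amine by addition–elimination at C3, closing ring B to 25.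

**Further compounds**
F1 | step 3 | 2,2,2-trifluoroethyl (1R)-3-methyl-4-[(triisopropylsilyl)oxy]cyclohex-3-ene-1-carboxylate | FC(F)(F)COC(=O)[C@H]1CC(C)=C(O[Si](C(C)C)(C(C)C)C(C)C)CC1
F2 | step 3 | {(1R)-3-methyl-4-[(triisopropylsilyl)oxy]cyclohex-3-en-1-yl}methanol | OC[C@H]1CC(C)=C(O[Si](C(C)C)(C(C)C)C(C)C)CC1
F3 | step 3 | tert-butyl({(1R)-3-methyl-4-[(triisopropylsilyl)oxy]cyclohex-3-en-1-yl}methoxy)dimethylsilane | CC(C)(C)[Si](C)(C)OC[C@H]1CC(C)=C(O[Si](C(C)C)(C(C)C)C(C)C)CC1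
F4 | step 3 | (4R)-4-{[(tert-butyldimethylsilyl)oxy]methyl}-2-methylcyclohex-2-en-1-one | CC1=C[C@H](CO[Si](C)(C)C(C)(C)C)CCC1=O
F5 | step 3 | (2S,3S,4S)-4-{[(tert-butyldimethylsilyl)oxy]methyl}-2,3-dihydroxy-2-methylcyclohexan-1-one | C1CC(=O)[C@@](C)(O)[C@@H](O)[C@@H]1CO[Si](C)(C)C(C)(C)C
F6 | step 3 | (2S,3S,4S)-4-{[(tert-butyldimethylsilyl)oxy]methyl}-2-methyl-2,3-bis[(triethylsilyl)oxy]cyclohexan-1-one | C1CC(=O)[C@@](C)(O[Si](CC)(CC)CC)[C@@H](O[Si](CC)(CC)CC)[C@@H]1CO[Si](C)(C)C(C)(C)C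
F7 | step 3 | (4S,5S,6S)-4-{[(tert-butyldimethylsilyl)oxy]methyl}-6-methyl-5,6-bis[(triethylsilyl)oxy]cyclohex-2-en-1-one | C1=CC(=O)[C@@](C)(O[Si](CC)(CC)CC)[C@@H](O[Si](CC)(CC)CC)[C@@H]1CO[Si](C)(C)C(C)(C)C
F8 | step 6 | (2S,4S,5S)-2-bromo-4-{[(tert-butyldimethylsilyl)oxy]methyl}-2-methyl-5-[(trimethylsilyl)ethynyl]cyclohexan-1-one | C[C@]1(Br)C[C@H](CO[Si](C)(C)C(C)(C)C)[C@@H](C#C[Si](C)(C)C)CC1=O
F9 | step 18 | (4S,5S,6S)-3-[(1E,3E,5S,6R,7R)-5,6-dihydroxy-5,7-dimethyl-2-(pyrrolidin-1-yl)nona-1,3-dien-1-yl]-5,6-dihydroxy-4-(hydroxymethyl)-6-methylcyclohex-2-en-1-one | CC[C@@H](C)[C@@H](O)[C@@](C)(O)/C=C/C(N1CCCC1)=C\C1=CC(=O)[C@@](C)(O)[C@@H](O)[C@@H]1CO
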